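The route rests on cutting two neighbouring bonds of central ring B (C1 bears the ethano bridge, C2 and C6 the 4-hydroxybenzyl groups, C5 the hydroxyl): C1–CH2 of the bridge and C6–CH2Ar. The feature exploited is the C5 oxygen beside C6: it polarises a C1≡C6 aryne so that carbon nucleophiles enter at C1. Insertion of this aryne into the CH2–C(=O) bond of an aroylacetate sets an acetate arm on C1 and a 4-benzyloxybenzoyl group, a latent benzyl, on C6 in one operation. The precursor is an ortho-silylaryl triflate already carrying the C5 benzyl ether and the C2 benzyl group. Ring A is added afterwards as a Grignard reagent.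

Key step: step 6

Remark on the chemistry: the target has no stereocentre. The stereocentres of 12 and 19 form without control and are erased again, so both are drawn without configuration. The ring-A phenol must be masked before magnesium insertion, hence step 9.

Step 1
Reactants: 1 2-bromoresorcinol; 2 4-(benzyloxy)benzyl alcohol
Product: 3 4-[4-(benzyloxy)benzyl]-2-bromobenzene-1,3-diol
Conditions: 1 (3 equiv), p-TsOH·H2O (10 mol%), HFIP/CH2Cl2, rt, slow addition of 2 (1 equiv)
Reagents that add atoms: none
Why: Acid-catalysed Friedel–Crafts benzylation, in which the 4-benzyloxybenzyl cation released from 2 in the ionising medium is captured at C4 of 1 (ortho to one hydroxyl, para to the other; C4 and C6 are equivalent and C5 is not activated), while slow addition of 2 to an excess of recoverable 1 holds back a second alkylation and self-condensation.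

Step 2
Reactants: 3 4-[4-(benzyloxy)benzyl]-2-bromobenzene-1,3-diol
Product: 4 3-(benzyloxy)-6-[4-(benzyloxy)benzyl]-2-bromophenol
Conditions: BnBr (1.0 equiv), K2CO3 (1.05 equiv), DMF, 0 °C → rt
Reagents that add atoms: benzyl bromide, BrCc1ccccc1
Why: Williamson ether synthesis under steric control, since with one equivalent each of base and halide the hydroxyl flanked by Br and H should be deprotonated and alkylated ahead of the one wedged between Br and the CH2Ar group.

Step 3
Reactants: 4 3-(benzyloxy)-6-[4-(benzyloxy)benzyl]-2-bromophenol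
Product: 5 {3-(benzyloxy)-6-[4-(benzyloxy)benzyl]-2-bromophenoxy}trimethylsilane
Conditions: HMDS (1.5 equiv), THF, 70 °C; evaporation in vacuo, used crude
Reagents that add atoms: hexamethyldisilazane, C[Si](C)(C)N[Si](C)(C)C
Why: O-Silylation of a phenol with HMDS leaves only volatile material beside the silyl ether, so 5 is obtained by evaporation without contact with water or silica.

Step 4
Reactants: 5 {3-(benzyloxy)-6-[4-(benzyloxy)benzyl]-2-bromophenoxy}trimethylsilane
Product: 8 3-(benzyloxy)-6-[4-(benzyloxy)benzyl]-2-(trimethylsilyl)phenyl trifluoromethanesulfonate, via aryllithium 6 (not isolated), via lithium phenoxide 7 (not isolated)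
Conditions: n-BuLi (1.1 equiv), THF, −90 °C; then Tf2O (1.2 equiv), −90 → −20 °C
Reagents that add atoms: trifluoromethanesulfonic anhydride, O=S(=O)(OS(=O)(=O)C(F)(F)F)C(F)(F)F
Why: Bromine–lithium exchange outruns deprotonation of the benzylic positions at this temperature, 6 then takes the silyl group from the neighbouring oxygen (1,3 O→C shift, retro-Brook rearrangement), and the freed phenoxide 7 is trapped by Tf2O, which is the standard entry to ortho-silylaryl triflates.

Step 5
Reactants: 9 4′-(benzyloxy)acetophenone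
Product: 10 methyl 3-[4-(benzyloxy)phenyl]-3-oxopropanoate
Conditions: NaH (2.2 equiv), (MeO)2CO (3 equiv), THF, reflux; then 1 M HCl
Reagents that add atoms: dimethyl carbonate, COC(=O)OC
Why: Crossed Claisen condensation of the ketone enolate with non-enolisable dimethyl carbonate, pulled to completion by irreversible deprotonation of the β-ketoester.

Step 6
Reactants: 8 3-(benzyloxy)-6-[4-(benzyloxy)benzyl]-2-(trimethylsilyl)phenyl trifluoromethanesulfonate; 10 methyl 3-[4-(benzyloxy)phenyl]-3-oxopropanoate
Product: 13 methyl 2-{3-(benzyloxy)-2-[4-(benzyloxy)benzoyl]-6-[4-(benzyloxy)benzyl]phenyl}acetate, via aryne 11 (not isolated), via benzocyclobutenoxide 12 (not isolated)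
Conditions: 8 (1.25 equiv), 10 (1.0 equiv), CsF (2.5 equiv), MeCN, 80 °C
Reagents that add atoms: none
Why: Fluoride attacks silicon in 8 and triflate departs to give aryne 11; the enolate of 10 bonds through its α-carbon to C1, the charge that builds up on C6 closes onto the aroyl carbonyl to give 12, and cleavage of this strained four-membered ring leaves the aroyl group on C6 and the ester-stabilised CH2CO2Me arm on C1, a formal insertion into the Cα–C(=O) bond. The closest known reaction type is the aryne acyl-alkylation of β-ketoesters with CsF in MeCN, established for aroylacetates and for 3-alkoxyarynes. No ring remains in 13 (the four-membered ring of 12 forms by 4-exo-trig attack of C6 on the ketone and opens again) and no stereocentre is created in 13. The selectivity required is regiochemical: the inductively withdrawing C5 benzyloxy group distorts 11 so that C1 is the more linear and more electrophilic aryne carbon and stabilises charge on the adjacent C6, which should outweigh the modest shielding of C1 by the flexible C2 CH2Ar group. Ring closure must also beat protonation at C6, which the aprotic medium and the use of 10 as limiting component favour.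

Step 7
Reactants: 13 methyl 2-{3-(benzyloxy)-2-[4-(benzyloxy)benzoyl]-6-[4-(benzyloxy)benzyl]phenyl}acetate
Product: 14 methyl 2-{3-(benzyloxy)-2,6-bis[4-(benzyloxy)benzyl]phenyl}acetate
Conditions: Et3SiH (5 equiv), TFA, CH2Cl2, 0 °C → rt
Reagents that add atoms: none
Why: Ionic hydrogenation, in which two successive hydride transfers from the silane go first to the protonated carbonyl carbon and then to the diarylmethyl cation, both stabilised by the para-benzyloxy donor, while the ester and the aryl benzyl ethers tolerate TFA at room temperature.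

Step 8
Reactants: 14 methyl 2-{3-(benzyloxy)-2,6-bis[4-(benzyloxy)benzyl]phenyl}acetate
Product: 15 2-{3-(benzyloxy)-2,6-bis[4-(benzyloxy)benzyl]phenyl}acetaldehyde
Conditions: i-Bu2AlH (1.1 equiv), CH2Cl2/toluene, −78 °C; then aq. potassium sodium tartrate
Reagents that add atoms: none
Why: Partial ester reduction with i-Bu2AlH, which at −78 °C in a non-coordinating solvent halts at the aldehyde oxidation level until the quench, and nothing else in 14 is reducible.

Step 9
Reactants: 16 3-bromo-5-methoxyphenol
Product: 17 1-(benzyloxy)-3-bromo-5-methoxybenzene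
Conditions: BnBr (1.1 equiv), K2CO3 (1.5 equiv), acetone, reflux
Reagents that add atoms: benzyl bromide, BrCc1ccccc1
Why: Williamson ether synthesis masks the acidic phenol, which would otherwise destroy the Grignard reagent, with the same group as every other phenol so that one final operation frees them all.

Step 10
Reactants: 17 1-(benzyloxy)-3-bromo-5-methoxybenzene; 15 2-{3-(benzyloxy)-2,6-bis[4-(benzyloxy)benzyl]phenyl}acetaldehyde
Product: 19 rac-1-[3-(benzyloxy)-5-methoxyphenyl]-2-{3-(benzyloxy)-2,6-bis[4-(benzyloxy)benzyl]phenyl}ethan-1-ol, via arylmagnesium bromide 18 (not isolated)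
Conditions: 17 (1.5 equiv), Mg turnings (iodine-activated), THF, reflux; then 15, THF, −40 → 0 °C; sat. aq. NH4Cl
Reagents that add atoms: none
Why: Grignard formation followed by 1,2-addition to the aldehyde, with low temperature and a modest excess of 18 offsetting enolisation, and the carbinol stereocentre forms as a racemate, which does not matter because step 11 removes it.

Step 11
Reactants: 19 rac-1-[3-(benzyloxy)-5-methoxyphenyl]-2-{3-(benzyloxy)-2,6-bis[4-(benzyloxy)benzyl]phenyl}ethan-1-ol
Product: 20 2,4-bis(4-hydroxybenzyl)-3-[2-(3-hydroxy-5-methoxyphenyl)ethyl]phenol (CNP0518900.0)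
Conditions: H2 (1–4 bar), 10% Pd/C, EtOH/EtOAc, cat. aq. HCl, rt → 40 °C
Reagents that add atoms: none
Why: Catalytic hydrogenolysis over palladium cleaves the four aryl benzyl ethers and, with a trace of acid, the secondary benzylic C–OH bond, and any acid-induced loss of water to an alkene would be harmless because hydrogenation leads to the same CH2–CH2 bridge, while the methyl ether and the diarylmethane bonds are untouched.

Compound list
1 | 2-bromoresorcinol (2-bromobenzene-1,3-diol) | Oc1cccc(O)c1Br | starting material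
2 | 4-(benzyloxy)benzyl alcohol | OCc1ccc(OCc2ccccc2)cc1 | starting material
3 | 4-[4-(benzyloxy)benzyl]-2-bromobenzene-1,3-diol | Oc1ccc(Cc2ccc(OCc3ccccc3)cc2)c(O)c1Br | intermediate
4 | 3-(benzyloxy)-6-[4-(benzyloxy)benzyl]-2-bromophenol | Oc1c(Br)c(OCc2ccccc2)ccc1Cc1ccc(OCc2ccccc2)cc1 | intermediate
5 | {3-(benzyloxy)-6-[4-(benzyloxy)benzyl]-2-bromophenoxy}trimethylsilane | C[Si](C)(C)Oc1c(Br)c(OCc2ccccc2)ccc1Cc1ccc(OCc2ccccc2)cc1 | intermediate
6 | {6-(benzyloxy)-3-[4-(benzyloxy)benzyl]-2-(trimethylsilyloxy)phenyl}lithium | [Li]c1c(O[Si](C)(C)C)c(Cc2ccc(OCc3ccccc3)cc2)ccc1OCc1ccccc1 | intermediate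
7 | lithium 3-(benzyloxy)-6-[4-(benzyloxy)benzyl]-2-(trimethylsilyl)phenoxide | [Li+].[O-]c1c([Si](C)(C)C)c(OCc2ccccc2)ccc1Cc1ccc(OCc2ccccc2)cc1 | intermediate
8 | 3-(benzyloxy)-6-[4-(benzyloxy)benzyl]-2-(trimethylsilyl)phenyl trifluoromethanesulfonate | C[Si](C)(C)c1c(OCc2ccccc2)ccc(Cc2ccc(OCc3ccccc3)cc2)c1OS(=O)(=O)C(F)(F)F | intermediate
9 | 4′-(benzyloxy)acetophenone | CC(=O)c1ccc(OCc2ccccc2)cc1 | starting material
10 | methyl 3-[4-(benzyloxy)phenyl]-3-oxopropanoate | COC(=O)CC(=O)c1ccc(OCc2ccccc2)cc1 | intermediate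
11 | 3-(benzyloxy)-6-[4-(benzyloxy)benzyl]benzyne (1,2-didehydrobenzene) | C1(Cc2ccc(OCc3ccccc3)cc2)=CC=C(OCc2ccccc2)C#C1 | intermediate
12 | caesium 5-(benzyloxy)-2-[4-(benzyloxy)benzyl]-7-[4-(benzyloxy)phenyl]-8-(methoxycarbonyl)bicyclo[4.2.0]octa-1,3,5-trien-7-olate (racemic mixture of diastereomers; both stereocentres vanish on ring opening) | COC(=O)C1c2c(Cc3ccc(OCc4ccccc4)cc3)ccc(OCc3ccccc3)c2C1([O-])c1ccc(OCc2ccccc2)cc1.[Cs+] | intermediate
13 | methyl 2-{3-(benzyloxy)-2-[4-(benzyloxy)benzoyl]-6-[4-(benzyloxy)benzyl]phenyl}acetate | COC(=O)Cc1c(Cc2ccc(OCc3ccccc3)cc2)ccc(OCc2ccccc2)c1C(=O)c1ccc(OCc2ccccc2)cc1 | intermediate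
14 | methyl 2-{3-(benzyloxy)-2,6-bis[4-(benzyloxy)benzyl]phenyl}acetate | COC(=O)Cc1c(Cc2ccc(OCc3ccccc3)cc2)ccc(OCc2ccccc2)c1Cc1ccc(OCc2ccccc2)cc1 | intermediate
15 | 2-{3-(benzyloxy)-2,6-bis[4-(benzyloxy)benzyl]phenyl}acetaldehyde | O=CCc1c(Cc2ccc(OCc3ccccc3)cc2)ccc(OCc2ccccc2)c1Cc1ccc(OCc2ccccc2)cc1 | intermediate
16 | 3-bromo-5-methoxyphenol | COc1cc(O)cc(Br)c1 | starting material
17 | 1-(benzyloxy)-3-bromo-5-methoxybenzene | COc1cc(Br)cc(OCc2ccccc2)c1 | intermediate
18 | [3-(benzyloxy)-5-methoxyphenyl]magnesium bromide | COc1cc([Mg]Br)cc(OCc2ccccc2)c1 | intermediate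
19 | rac-1-[3-(benzyloxy)-5-methoxyphenyl]-2-{3-(benzyloxy)-2,6-bis[4-(benzyloxy)benzyl]phenyl}ethan-1-ol (racemate) | COc1cc(OCc2ccccc2)cc(C(O)Cc2c(Cc3ccc(OCc4ccccc4)cc3)ccc(OCc3ccccc3)c2Cc2ccc(OCc3ccccc3)cc2)c1 | intermediate
20 | 2,4-bis(4-hydroxybenzyl)-3-[2-(3-hydroxy-5-methoxyphenyl)ethyl]phenol (CNP0518900.0, achiral) | COc1cc(O)cc(CCc2c(Cc3ccc(O)cc3)ccc(O)c2Cc2ccc(O)cc2)c1 | target

Total step count: 11. Longest linear sequence: 9 (steps 1, 2, 3, 4, 6, 7, 8, 10, 11).

Steps most likely to fail

Step 6 (aryne insertion).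
- What may go wrong: the C2 benzyl group steers the enolate to the wrong aryne carbon. Alternatively, C6 picks up a proton before it can close onto the electron-rich, weakly electrophilic aroyl carbonyl, so that only plain α-arylation takes place.
- The fallback gives up the aryne and makes the two bonds one after the other, by organolithium addition and cross-coupling. It sets out from 4 and comes back at 15.
- Treatment of 4 with n-BuLi (2.2 equiv, THF, −78 °C; O-deprotonation, then Br–Li exchange) and 4-(benzyloxy)benzaldehyde should give racemic 3-(benzyloxy)-6-[4-(benzyloxy)benzyl]-2-{[4-(benzyloxy)phenyl](hydroxy)methyl}phenol F1.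
- Et3SiH/TFA in CH2Cl2 removes the doubly benzylic hydroxyl to give 3-(benzyloxy)-2,6-bis[4-(benzyloxy)benzyl]phenol F2.
- Tf2O/pyridine converts it into 3-(benzyloxy)-2,6-bis[4-(benzyloxy)benzyl]phenyl trifluoromethanesulfonate F3.
- Stille allylation (allyltributylstannane, PdCl2(PPh3)2, LiCl, DMF, 100 °C) gives 2-allyl-4-(benzyloxy)-1,3-bis[4-(benzyloxy)benzyl]benzene F4.
- Lemieux–Johnson cleavage (cat. OsO4, NaIO4, 2,6-lutidine, dioxane/H2O) delivers 15.

Step 7 (ionic reduction of the ketone).
- What may go wrong: hydride transfer from the bulky silane to a carbonyl carbon shielded on both faces by the ortho substituents of ring B is sluggish. Prolonged acid exposure then erodes the benzyl ether next to the ketone or draws the neighbouring ester into lactonisation.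
- The fallback replaces the first, difficult hydride transfer by a small metal hydride and restores the aldehyde level by oxidation. It sets out from 13 and comes back at 15.
- LiAlH4 (THF, 0 °C → rt) reduces ketone and ester to racemic 2-{3-(benzyloxy)-6-[4-(benzyloxy)benzyl]-2-{[4-(benzyloxy)phenyl](hydroxy)methyl}phenyl}ethan-1-ol F5.
- Et3SiH/BF3·OEt2 (CH2Cl2, −20 → 0 °C) removes only the readily ionised diaryl carbinol hydroxyl to give 2-{3-(benzyloxy)-2,6-bis[4-(benzyloxy)benzyl]phenyl}ethan-1-ol F6.
- Dess–Martin periodinane oxidises the primary alcohol to 15.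

Step 1 (Friedel–Crafts mono-benzylation).
- What may go wrong: a second alkylation at the remaining activated position of the resorcinol ring, and self-condensation of the benzylic cation source.
- The fallback uses acylation in place of alkylation, so that the deactivating carbonyl stops substitution after one event. Its hydrogen bond to the adjacent hydroxyl also decides which oxygen is benzylated, so the site selectivity of step 2 is no longer needed. It sets out from 1 and comes back at 4.
- Heating 1 with 4-hydroxybenzoic acid in BF3·OEt2 (90 °C, Nencki-type Friedel–Crafts acylation) should give (3-bromo-2,4-dihydroxyphenyl)(4-hydroxyphenyl)methanone F7.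
- BnBr (2.1 equiv)/K2CO3 in acetone alkylates the two non-chelated phenols to give [4-(benzyloxy)-3-bromo-2-hydroxyphenyl][4-(benzyloxy)phenyl]methanone F8.
- Et3SiH/TFA reduces the electron-rich, unhindered ketone to the methylene group of 4.

Further compounds
F1 | step 6 | rac-3-(benzyloxy)-6-[4-(benzyloxy)benzyl]-2-{[4-(benzyloxy)phenyl](hydroxy)methyl}phenol | Oc1c(C(O)c2ccc(OCc3ccccc3)cc2)c(OCc2ccccc2)ccc1Cc1ccc(OCc2ccccc2)cc1
F2 | step 6 | 3-(benzyloxy)-2,6-bis[4-(benzyloxy)benzyl]phenol | Oc1c(Cc2ccc(OCc3ccccc3)cc2)c(OCc2ccccc2)ccc1Cc1ccc(OCc2ccccc2)cc1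
F3 | step 6 | 3-(benzyloxy)-2,6-bis[4-(benzyloxy)benzyl]phenyl trifluoromethanesulfonate | FC(F)(F)S(=O)(=O)Oc1c(Cc2ccc(OCc3ccccc3)cc2)c(OCc2ccccc2)ccc1Cc1ccc(OCc2ccccc2)cc1
F4 | step 6 | 2-allyl-4-(benzyloxy)-1,3-bis[4-(benzyloxy)benzyl]benzene | C=CCc1c(Cc2ccc(OCc3ccccc3)cc2)c(OCc2ccccc2)ccc1Cc1ccc(OCc2ccccc2)cc1
F5 | step 7 | rac-2-{3-(benzyloxy)-6-[4-(benzyloxy)benzyl]-2-{[4-(benzyloxy)phenyl](hydroxy)methyl}phenyl}ethan-1-ol | OCCc1c(Cc2ccc(OCc3ccccc3)cc2)ccc(OCc2ccccc2)c1C(O)c1ccc(OCc2ccccc2)cc1
F6 | step 7 | 2-{3-(benzyloxy)-2,6-bis[4-(benzyloxy)benzyl]phenyl}ethan-1-ol | OCCc1c(Cc2ccc(OCc3ccccc3)cc2)ccc(OCc2ccccc2)c1Cc1ccc(OCc2ccccc2)cc1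
F7 | step 1 | (3-bromo-2,4-dihydroxyphenyl)(4-hydroxyphenyl)methanone | O=C(c1ccc(O)cc1)c1ccc(O)c(Br)c1O
F8 | step 1 | [4-(benzyloxy)-3-bromo-2-hydroxyphenyl][4-(benzyloxy)phenyl]methanone | O=C(c1ccc(OCc2ccccc2)cc1)c1ccc(OCc2ccccc2)c(Br)c1O
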